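(The earlier runs and the new flask stem from a simulated flask on assumed constants; scatter was added.)

The easy step first: read what is left of the starting material, not what was made, and subtract. You asked for a quick number on the south-east flask and guessed that it is merely slow, since the north-west run was still climbing at its last reading.

the same everywhere: starting material 0.40 M; free catalyst 4.4 mM

| flask | second substrate | reagent | temperature | remark | time |
|---|---|---|---|---|---|
| south-east | 0.40 M | 0.80 M | 5 °C | the very flask that is asked about, followed so far |  |
| north-west | 0.40 M | 1.2 M | −10 °C | run made earlier |  |
| flask | 0.400 M | 0.800 M | 5 °C |  | 80 min |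

| run | time / min | target / % | starting material / % |
|---|---|---|---|
| south-east | 4.00 | 7.0 | 90.4 |
| south-east | 6.00 | 11.0 | 90.1 |
| south-east | 8.00 | 10.7 | 87.9 |
| south-east | 15.0 | 12.9 | 87.2 |
| south-east | 20.0 | 13.6 | 88.3 |
| south-east | 30.0 | 11.3 | 86.8 |
| south-east | 50.0 | 12.7 | 86.7 |
| north-west | 0.500 | 0.1 | 100.0 |
| north-west | 0.833 | 2.1 | 98.1 |
| north-west | 1.33 | 2.2 | 97.5 |
| north-west | 2.00 | 4.4 | 95.7 |
| north-west | 3.00 | 4.8 | 94.3 |
| north-west | 4.00 | 10.7 | 93.9 |
| north-west | 6.00 | 10.3 | 90.5 |

(each reading ± 1 percentage point)

- ochre: change nothing and wait 80 min more
- grey: at 80 min add reagent, 50.0% of the amount charged, then wait 80 min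
- amber: at 80 min take out 90% of the target then present, then wait 80 min
- red: at 80 min add free catalyst, 100% of the amount charged, then wait 80 min
- blue: at 80 min raise the temperature by 15 K, then wait 80 min

- removed target is counted in
- the numbers in the tables scatter with a standard deviation of 1 percentage point
- additions bring no volume worth counting

- target, in percent of the starting material first charged, at 80 min
- the remedy with the largest gain of target, or "none" below 2 percentage points (ochre / grey / amber / red / blue / none)
- target present, with what was taken out counted in, in percent of the starting material first charged, after ochre
- target present, with what was taken out counted in, in percent of the starting material first charged, after red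

From 15.0 min to 50.0 min the south-east readings of starting material go from 87.2% to 86.7%, with a scatter of 1 percentage point on each, and they average 87.2%. So we read the south-east flask as standing still. The north-west run, colder and richer in reagent, ended at 6.00 min with 10.3% of target, less than the 12.8% used up in the south-east flask, so its climb says nothing against a stop.

Reagent does not look short in the south-east flask: the 0.0510 M of starting material that reacted is less than the 0.800 M of reagent charged. We therefore bet on the catalyst. The used starting material over the free catalyst charged comes to 11.6, and this is the catalyst's working life, the turnover number, starting material used per free catalyst charged.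

On that bet we reckon 12.8% at 80 min and the same after ochre. Grey, amber and blue bring no fresh catalyst, so we expect no gain from them. Red, on the same bet, should buy the same count again, and we reckon 25.5% after it.

The forecast stands a little below us, with 12.4% now, 12.5% after ochre and 23% after red, and picks red, while granting that the “data alone cannot separate catalyst death from equilibrium”.

The south-east flask gives 12.7% at 80 min, 12.7% after ochre and 25.4% after red, so red is best with a gain of 13 points.

    reagent + catalyst intermediate B → free catalyst + second product (k = 4.98 M⁻¹ min⁻¹, Ea = 52.0 kJ mol⁻¹)
    second substrate + free catalyst ⇌ catalyst intermediate B (K = 5.48 M⁻¹, k = 217 M⁻¹ min⁻¹, Ea = 51.0 kJ mol⁻¹, ΔH = −3.00 kJ mol⁻¹)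
    starting material + free catalyst ⇌ catalyst intermediate A (K = 1.20 M⁻¹, k = 130 M⁻¹ min⁻¹, Ea = 39.0 kJ mol⁻¹, ΔH = −32.0 kJ mol⁻¹)
    second substrate + catalyst intermediate B → spent catalyst (k = 1.27 M⁻¹ min⁻¹, Ea = 52.0 kJ mol⁻¹)
    reagent + catalyst intermediate A → free catalyst + target (k = 38.7 M⁻¹ min⁻¹, Ea = 59.0 kJ mol⁻¹)
    (constants at 5 °C)

Put back into our number, the first charge made 11.6 turnovers and the added charge 11.5, against our 11.6. But the number belongs to this charge of second substrate. Second substrate takes up free catalyst as catalyst intermediate B, and more of it turns that into spent catalyst, which stands at 100% at 80.0 min. These two steps together are part of the reason for the stop: without the last one the flask reaches 88.3%, not 12.7%. At 0.339 M or 0.514 M of second substrate, the other amounts and the time held, the target at 80 min has moved by 5 percentage points.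

With 0.0011 M of free catalyst and the rest held, our number gives 3.19%, and that neighbour flask computes to 3.18%.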